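**Retrosynthetic overview**
- The target is reached by late allylic oxidation (CH3 to CHO) of the isopropenyl group of the corresponding bis-tiglate.
- The bis-tiglate comes from a diol, whose benzylic (R)-carbinol is set by asymmetric transfer hydrogenation of an aryl methyl ketone.
- Key disconnection: the C2–C3 bond (and then O1–C2) of the dihydrobenzofuran, made in one flask from 5-acetylsalicylaldehyde and a chiral methallyl sulfonium ylide. The allylic carbon, an electrophile in methallyl bromide, is used as a carbanion toward the equally electrophilic aldehyde carbon, then reverts to an electrophile toward the phenoxide.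
- Ring order: the benzene ring is bought; the dihydrofuran ring is the only ring formed, in the key step, together with both ring stereocentres.

Assumption: the isothiocineole enantiomer made from (S)-limonene is taken to be the one that gives the (S,S)-vinyl epoxide in the key step; if the sense of induction is the reverse, the mirror-image sulfide from (R)-limonene is used and nothing else changes.

**Route**

Step 1
Reactants: 1 isothiocineole, (1S,4R,5S)-4,7,7-trimethyl-6-thiabicyclo[3.2.1]octane (C4 methyl cis to sulfur; one step from (S)-limonene, both enantiomers are sold); 2 3-bromo-2-methylprop-1-ene (methallyl bromide)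
Product: 3 (1S,4R,5S,6S)-4,7,7-trimethyl-6-(2-methylprop-2-en-1-yl)-6-thiabicyclo[3.2.1]octan-6-ium trifluoromethanesulfonate
Conditions: 2 (2 equiv), LiOSO2CF3 (3 equiv), CH2Cl2/H2O 1:1, rt, 24 h
Reagents that add atoms: lithium trifluoromethanesulfonate, [Li+].[O-]S(=O)(=O)C(F)(F)F
Why: SN2 S-alkylation of the thioether by the allylic bromide, driven by exchange of bromide for non-nucleophilic triflate; alkylation on the less hindered sulfur lone pair gives a single sulfonium diastereomer.

Step 2
Reactants: 3 sulfonium triflate; 4 5-acetyl-2-hydroxybenzaldehyde (5-acetylsalicylaldehyde)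
Product: 7 1-[(2R,3S)-3-hydroxy-2-(prop-1-en-2-yl)-2,3-dihydro-1-benzofuran-5-yl]ethan-1-one, via sulfonium ylide 5 (not isolated), via trans-vinyl epoxide 6 (not isolated)
Conditions: 3 (1.2 equiv), KOH (2.5 equiv), MeCN/H2O 9:1, 0 °C to rt, then 40 °C
Reagents that add atoms: none
Why: Proposed new method: KOH forms the phenoxide of 4 and the allylic ylide 5, whose carbanion carbon attacks the aldehyde carbon on the ylide face left open by the bicyclic sulfide; the anti betaine closes to the trans (2S,3S)-epoxide 6 with loss of sulfide 1 (sets C3), and the ortho phenoxide then opens 6 at the allylic carbon by a 5-endo SN2 with inversion (sets C2, trans to the C3 oxygen), a formal [4+1] annulation whose closest known relatives are the isothiocineole-mediated asymmetric Corey–Chaykovsky epoxidation of aldehydes with allylic sulfonium salts and the conversion of salicylaldehydes into 2,3-dihydrobenzofuran-3-ols by sulfoxonium methylide.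

Step 3
Reactants: 7 hydroxy ketone
Product: 8 (2R,3S)-5-[(1R)-1-hydroxyethyl]-2-(prop-1-en-2-yl)-2,3-dihydro-1-benzofuran-3-ol
Conditions: RuCl(p-cymene)[(R,R)-TsDPEN] (1 mol%), HCO2Na (5 equiv), H2O/MeOH 1:1, 40 °C
Reagents that add atoms: none
Why: Noyori asymmetric transfer hydrogenation of an aryl methyl ketone, in which the (R,R)-TsDPEN ruthenium hydride sets the (R)-carbinol under catalyst control while the isolated alkene and the acid-sensitive C3 alcohol are untouched in near-neutral aqueous formate.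

Step 4
Reactants: 8 diol; 9 (2E)-2-methylbut-2-enoyl chloride (tigloyl chloride)
Product: 10 (1R)-1-[(2R,3S)-3-{[(2E)-2-methylbut-2-enoyl]oxy}-2-(prop-1-en-2-yl)-2,3-dihydro-1-benzofuran-5-yl]ethyl (2E)-2-methylbut-2-enoate
Conditions: 9 (3 equiv), pyridine (6 equiv), DMAP (0.2 equiv), CH2Cl2, 0 °C to rt
Reagents that add atoms: none
Why: DMAP-catalysed acylation of both secondary alcohols with retention at the carbinol carbons; the (E)-tiglate geometry is the stable one and the weak base pyridine avoids vinylketene formation and deconjugation.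

Step 5
Reactants: 10 bis-tiglate
Product: 12 the target (1R)-1-[(2R,3S)-3-{[(2E)-2-methylbut-2-enoyl]oxy}-2-(3-oxoprop-1-en-2-yl)-2,3-dihydro-1-benzofuran-5-yl]ethyl (2E)-2-methylbut-2-enoate, via allylic alcohol 11 (not isolated)
Conditions: SeO2 (0.5 equiv), t-BuOOH (4 equiv, in decane), CH2Cl2, rt then 40 °C until 11 is consumed
Reagents that add atoms: selenium dioxide, O=[Se]=O; tert-butyl hydroperoxide, CC(C)(C)OO
Why: SeO2/t-BuOOH allylic oxidation (ene reaction then [2,3]-sigmatropic shift) attacks the only electron-rich alkene at its methyl group (CH3 preferred over the ring CH), and the same reagents take the primary allylic alcohol 11 on to the enal; the electron-poor tiglate alkenes react far more slowly and no stereocentre is involved.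

**Compound list**
1 | isothiocineole, (1S,4R,5S)-4,7,7-trimethyl-6-thiabicyclo[3.2.1]octane | C[C@@H]1CC[C@H]2C[C@@H]1SC2(C)C | starting material
2 | 3-bromo-2-methylprop-1-ene | C=C(C)CBr | starting material
3 | (1S,4R,5S,6S)-4,7,7-trimethyl-6-(2-methylprop-2-en-1-yl)-6-thiabicyclo[3.2.1]octan-6-ium trifluoromethanesulfonate | C[C@@H]1CC[C@H]2C[C@@H]1[S@+](CC(C)=C)C2(C)C.[O-]S(=O)(=O)C(F)(F)F | intermediate
4 | 5-acetyl-2-hydroxybenzaldehyde | CC(=O)c1ccc(O)c(C=O)c1 | starting material
5 | sulfonium ylide of 3 (carbanion on the allylic carbon bound to sulfur) | C[C@@H]1CC[C@H]2C[C@@H]1[S@+]([CH-]C(C)=C)C2(C)C | intermediate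
6 | 1-{4-hydroxy-3-[(2S,3S)-3-(prop-1-en-2-yl)oxiran-2-yl]phenyl}ethan-1-one (present as its phenoxide) | CC(=O)c1ccc(O)c(c1)[C@@H]1O[C@H]1C(C)=C | intermediate
7 | 1-[(2R,3S)-3-hydroxy-2-(prop-1-en-2-yl)-2,3-dihydro-1-benzofuran-5-yl]ethan-1-one | C=C(C)[C@H]1Oc2ccc(C(C)=O)cc2[C@@H]1O | intermediate
8 | (2R,3S)-5-[(1R)-1-hydroxyethyl]-2-(prop-1-en-2-yl)-2,3-dihydro-1-benzofuran-3-ol | C=C(C)[C@H]1Oc2ccc([C@@H](C)O)cc2[C@@H]1O | intermediate
9 | (2E)-2-methylbut-2-enoyl chloride | C/C=C(\C)C(Cl)=O | starting material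
10 | (1R)-1-[(2R,3S)-3-{[(2E)-2-methylbut-2-enoyl]oxy}-2-(prop-1-en-2-yl)-2,3-dihydro-1-benzofuran-5-yl]ethyl (2E)-2-methylbut-2-enoate | C=C(C)[C@H]1Oc2ccc([C@@H](C)OC(=O)/C(C)=C/C)cc2[C@@H]1OC(=O)/C(C)=C/C | intermediate
11 | (1R)-1-[(2R,3S)-2-(3-hydroxyprop-1-en-2-yl)-3-{[(2E)-2-methylbut-2-enoyl]oxy}-2,3-dihydro-1-benzofuran-5-yl]ethyl (2E)-2-methylbut-2-enoate | C=C(CO)[C@H]1Oc2ccc([C@@H](C)OC(=O)/C(C)=C/C)cc2[C@@H]1OC(=O)/C(C)=C/C | intermediate
12 | (1R)-1-[(2R,3S)-3-{[(2E)-2-methylbut-2-enoyl]oxy}-2-(3-oxoprop-1-en-2-yl)-2,3-dihydro-1-benzofuran-5-yl]ethyl (2E)-2-methylbut-2-enoate | C=C(C=O)[C@H]1Oc2ccc([C@@H](C)OC(=O)/C(C)=C/C)cc2[C@@H]1OC(=O)/C(C)=C/C | target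

**Step count**
Total steps: 5. Longest linear sequence: 5 (steps 1 to 5; 4 steps from aldehyde 4).

**Steps most likely to fail**

Step 2 (key annulation). Risks: the phenoxide aldehyde is a weak electrophile, the phenoxide can be O-allylated by salt 3, the acetyl group can condense with the aldehyde under base, and a direct displacement of the sulfonium by the phenoxide would give the cis isomer. Fallback, from 4 back to 7: the phenol is masked and the two events are separated. Silylation of 4 (t-BuMe2SiCl, imidazole, DMF) gives 5-acetyl-2-[(tert-butyldimethylsilyl)oxy]benzaldehyde F1. Ylide 5, pre-formed from 3 with KN(SiMe3)2 in THF at −78 °C, epoxidises F1 to the isolable 1-{4-[(tert-butyldimethylsilyl)oxy]-3-[(2S,3S)-3-(prop-1-en-2-yl)oxiran-2-yl]phenyl}ethan-1-one F2, whose ratio and ee can be checked. Bu4NF in THF at 0 °C then frees the phenoxide of 6, which closes to 7 by the same epoxide opening.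

Step 5 (allylic oxidation). Risks: the reaction may stop at alcohol 11, the tiglate methyl groups may be oxidised slowly, or the C2–H may be attacked. Fallback, from 10 back to 12: ene-type chlorination of the isopropenyl group (Ca(OCl)2, solid CO2, CH2Cl2/H2O, 0 °C) gives (1R)-1-[(2R,3S)-2-(3-chloroprop-1-en-2-yl)-3-{[(2E)-2-methylbut-2-enoyl]oxy}-2,3-dihydro-1-benzofuran-5-yl]ethyl (2E)-2-methylbut-2-enoate F3. Oxidation of the allylic chloride with N-methylmorpholine N-oxide in MeCN at 40 °C (Kornblum–Ganem type) then gives aldehyde 12 without selenium.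

Step 4 (double acylation). Risks: the C3 alcohol is hindered, both benzylic esters can ionise or eliminate (the C3 ester toward the aromatic benzofuran), and the acid chloride can deconjugate. Fallback, from 8 back to 10: both alcohols are esterified with the unhindered saturated 2-(diethoxyphosphoryl)propanoic acid (N,N'-dicyclohexylcarbodiimide, DMAP, CH2Cl2) to give (1R)-1-[(2R,3S)-3-{[2-(diethoxyphosphoryl)propanoyl]oxy}-2-(prop-1-en-2-yl)-2,3-dihydro-1-benzofuran-5-yl]ethyl 2-(diethoxyphosphoryl)propanoate F4. A double Horner–Wadsworth–Emmons olefination with acetaldehyde (LiCl, DBU, MeCN, 0 °C) then builds both (E)-2-methylbut-2-enoates on the esters and gives 10.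

**Further compounds**
F1 | step 2 | 5-acetyl-2-[(tert-butyldimethylsilyl)oxy]benzaldehyde | CC(=O)c1ccc(O[Si](C)(C)C(C)(C)C)c(C=O)c1
F2 | step 2 | 1-{4-[(tert-butyldimethylsilyl)oxy]-3-[(2S,3S)-3-(prop-1-en-2-yl)oxiran-2-yl]phenyl}ethan-1-one | CC(=O)c1ccc(O[Si](C)(C)C(C)(C)C)c(c1)[C@@H]1O[C@H]1C(C)=C
F3 | step 5 | (1R)-1-[(2R,3S)-2-(3-chloroprop-1-en-2-yl)-3-{[(2E)-2-methylbut-2-enoyl]oxy}-2,3-dihydro-1-benzofuran-5-yl]ethyl (2E)-2-methylbut-2-enoate | C=C(CCl)[C@H]1Oc2ccc([C@@H](C)OC(=O)/C(C)=C/C)cc2[C@@H]1OC(=O)/C(C)=C/C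
F4 | step 4 | (1R)-1-[(2R,3S)-3-{[2-(diethoxyphosphoryl)propanoyl]oxy}-2-(prop-1-en-2-yl)-2,3-dihydro-1-benzofuran-5-yl]ethyl 2-(diethoxyphosphoryl)propanoate (epimer mixture at the two phosphorus-bearing carbons) | C=C(C)[C@H]1Oc2ccc([C@@H](C)OC(=O)C(C)P(=O)(OCC)OCC)cc2[C@@H]1OC(=O)C(C)P(=O)(OCC)OCC
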